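**Retrosynthetic overview** (isochromene numbering: C1, O2, C3, C4, C4a, C5, C6, C7, C8, C8a)
1. The acetate goes on last; ring A (pyran) comes from 6-endo addition of the C1 hydroxyl to a C3≡C4 alkyne on the finished carbocycle.
2. Ring B and the C7 carbinol come from a carbene-catalysed crossed benzoin: the C6 aldehyde, as an acyl anion, attacks the C7 methyl ketone.
3. The benzoin substrate is a lactol that stores the enal with its formyl group cis to C8a; it arises from a dihydropyranone (temporary O–C8 ring) by acetylide 1,2-addition and allylic transposition.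
4. The dihydropyranone, with C8 and C8a set, comes from an asymmetric hetero-Diels–Alder reaction with 2,2-dimethoxypropanal; the dienyne side chain comes from (S)-2-methylbutan-1-ol.
5. Ring order: temporary oxygen ring → ring B → ring A.

Assumption: the propargyl phosphonate, methyl 2,2-dimethoxypropanoate and both enantiomers of the two chiral catalysts are catalogue items. The catalyst enantiomer written in step 6 is assigned by analogy and would be confirmed on the first run; in step 8 the first run settles the choice.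

**Step 1**
Reactants: 1 (S)-2-methylbutan-1-ol; 2 2-(triphenyl-λ5-phosphanylidene)propanal
Product: 4 (2E,4S)-2,4-dimethylhex-2-enal, via (S)-2-methylbutanal 3 (not isolated)
Conditions: PhI(OAc)2 (1.1 equiv), 2,2,6,6-tetramethylpiperidin-1-oxyl (10 mol %), CH2Cl2, 23 °C; then 2, 40 °C
Reagents that add atoms: none
Why: Oxoammonium oxidation gives the volatile, epimerisable aldehyde without isolation and the stabilised ylide converts it to the (E)-enal by Wittig olefination, the C-methyl stereocentre coming unchanged from the chiral pool.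

**Step 2**
Reactants: 4 (2E,4S)-2,4-dimethylhex-2-enal; 5 diethyl [3-(trimethylsilyl)prop-2-yn-1-yl]phosphonate
Product: 7 (3E,5E,7S)-5,7-dimethylnona-3,5-dien-1-yne, via silyl dienyne 6 (not isolated)
Conditions: 5, LiN(SiMe3)2, THF, −78 °C; 4, −78 → 0 °C; then MeOH, K2CO3 (0.3 equiv), 23 °C
Reagents that add atoms: none
Why: The Horner–Wadsworth–Emmons reaction of the propargyl phosphonate anion gives the new disubstituted alkene mainly as the E isomer, and methanolysis then removes the alkynyl silyl group.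

**Step 3**
Reactants: 8 (E)-4-methoxybut-3-en-2-one
Product: 10 (E)-5-[(tert-butyldimethylsilyl)oxy]-1-methoxypent-1-en-3-one, via hydroxy enone 9 (not isolated)
Conditions: LiN(SiMe3)2, THF, −78 °C; CH2O (gas from cracked paraformaldehyde), −78 °C; then t-BuMe2SiOSO2CF3, −78 → 0 °C
Reagents that add atoms: formaldehyde C=O; tert-butyldimethylsilyl trifluoromethanesulfonate CC(C)(C)[Si](C)(C)OS(=O)(=O)C(F)(F)F
Why: The kinetic enolate forms at the methyl group (the only enolisable site), its aldol addition to formaldehyde installs C1, and silylating the lithium aldolate in the flask stops it cyclising to a dihydropyranone.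

**Step 4**
Reactants: 10 (E)-5-[(tert-butyldimethylsilyl)oxy]-1-methoxypent-1-en-3-one
Product: 11 (1E,3Z)-5-[(tert-butyldimethylsilyl)oxy]-1-methoxy-3-[(triethylsilyl)oxy]penta-1,3-diene
Conditions: Et3SiOSO2CF3, Et3N, Et2O, 0 °C
Reagents that add atoms: triethylsilyl trifluoromethanesulfonate CC[Si](CC)(CC)OS(=O)(=O)C(F)(F)F
Why: Soft enolisation with silyl triflate and amine gives the thermodynamically preferred (Z)-silyl enol ether, that is, a 4-substituted Danishefsky-type diene.

**Step 5**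
Reactants: 12 methyl 2,2-dimethoxypropanoate
Product: 13 2,2-dimethoxypropanal
Conditions: i-Bu2AlH (1.05 equiv), CH2Cl2, −78 °C; aqueous potassium sodium tartrate work-up
Reagents that add atoms: none
Why: Half-reduction of the ester stops at the aldehyde because the aluminium hemiacetal, chelated by an α-methoxy group, survives at −78 °C until work-up.

**Step 6**
Reactants: 11 (1E,3Z)-5-[(tert-butyldimethylsilyl)oxy]-1-methoxy-3-[(triethylsilyl)oxy]penta-1,3-diene; 13 2,2-dimethoxypropanal
Product: 15 (2R,3R)-3-{[(tert-butyldimethylsilyl)oxy]methyl}-2-(1,1-dimethoxyethyl)-2,3-dihydro-4H-pyran-4-one, via cycloadduct 14 (not isolated)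
Conditions: CrCl(C27H29NO2), i.e. chloro{2-(adamantan-1-yl)-6-[({(1R,2S)-2-oxido-2,3-dihydro-1H-inden-1-yl}imino)methyl]-4-methylphenolato}chromium (trivalent chromium, 5 mol %), 4 Å MS, t-BuOMe, 23 °C; then CF3CO2H (0.1 equiv), CH2Cl2, 0 °C
Reagents that add atoms: none
Why: In this endo-selective catalytic asymmetric hetero-Diels–Alder reaction the outward CH2OSi group of the (Z)-enol ether and the endo aldehyde substituent end up cis, which sets C8 and C8a as the 2,3-cis pair, while the chiral chromium Lewis acid sets the absolute sense (2R,3R) and acid then expels methoxytriethylsilane to give the enone.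

**Step 7**
Reactants: 7 (3E,5E,7S)-5,7-dimethylnona-3,5-dien-1-yne; 15 (2R,3R)-3-{[(tert-butyldimethylsilyl)oxy]methyl}-2-(1,1-dimethoxyethyl)-2,3-dihydro-4H-pyran-4-one
Product: 17 1-[(2R,3R)-3-{[(tert-butyldimethylsilyl)oxy]methyl}-4-[(3E,5E,7S)-5,7-dimethylnona-3,5-dien-1-yn-1-yl]-6-hydroxy-3,6-dihydro-2H-pyran-2-yl]ethan-1-one (anomer mixture), via propargylic alcohol 16 (not isolated)
Conditions: 7, n-BuLi, THF, −78 °C; CeCl3, −78 °C; 15, −78 °C; H2O quench; then pyridinium p-toluenesulfonate (0.2 equiv), acetone/H2O 10:1, 23 °C, stopped when the ketal is consumed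
Reagents that add atoms: water O
Why: The weakly basic cerium acetylide adds 1,2 to the vinylogous ester carbonyl without enolising C8a, and mild acid then ionises the tertiary allylic alcohol to the ring oxocarbenium ion, which water captures at C6 (Ferrier-type allylic transposition) to give a lactol that locks the formyl carbon cis to C8a while the same acid hydrolyses the dimethyl ketal to the C7 ketone, leaving C8 and C8a untouched.

**Step 8**
Reactants: 17 1-[(2R,3R)-3-{[(tert-butyldimethylsilyl)oxy]methyl}-4-[(3E,5E,7S)-5,7-dimethylnona-3,5-dien-1-yn-1-yl]-6-hydroxy-3,6-dihydro-2H-pyran-2-yl]ethan-1-one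
Product: 20 (4R,5R,6R)-3-[(3E,5E,7S)-5,7-dimethylnona-3,5-dien-1-yn-1-yl]-5,6-dihydroxy-4-(hydroxymethyl)-6-methylcyclohex-2-en-1-one, via open-chain enal 18 (not isolated), via silyl ether ketol 19 (not isolated)
Conditions: cis-2-(pentafluorophenyl)-5a,10b-dihydro-4H,6H-indeno[2,1-b][1,2,4]triazolo[4,3-d][1,4]oxazin-2-ium tetrafluoroborate (15 mol %, the enantiomer matched to the substrate), Et3N (0.5 equiv), 4 Å MS, THF, 23 °C; then HF·pyridine, 0 °C
Reagents that add atoms: none
Why: Proposed new method: the lactol opens reversibly to enal 18, the triazolylidene adds to the aldehyde to give a Breslow-type acyl anion at C6 whose only ring-forming outlet is attack on the neighbouring C7 methyl ketone (homoenolate closure would need a four-membered ring), and a chair-like transition state with 8-OH and the CH2OSi arm equatorial, the ketone methyl equatorial and the carbonyl oxygen axial places the new 7-OH cis to 8-OH (7R), reinforced by the matched catalyst enantiomer; the closest known reaction type is the intramolecular crossed aldehyde–ketone benzoin cyclisation with chiral triazolium carbenes, extended here to a lactol-masked enynal, and HF·pyridine then only removes the silyl group.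

**Step 9**
Reactants: 20 (4R,5R,6R)-3-[(3E,5E,7S)-5,7-dimethylnona-3,5-dien-1-yn-1-yl]-5,6-dihydroxy-4-(hydroxymethyl)-6-methylcyclohex-2-en-1-one
Product: 22 (7R,8R,8aR)-3-[(1E,3E,5S)-3,5-dimethylhepta-1,3-dien-1-yl]-7-hydroxy-7-methyl-6-oxo-6,7,8,8a-tetrahydro-1H-isochromen-8-yl acetate, via diol 21 (not isolated)
Conditions: AuCl(PPh3) (5 mol %), AgOSO2CF3 (5 mol %), CH2Cl2, 23 °C; then pyridine, Ac2O, 0 → 23 °C
Reagents that add atoms: acetic anhydride CC(=O)OC(C)=O
Why: Under π-acid activation the alkyne carbon C3 (δ-carbon of the enynone, bearing the dienyl group) is the electrophilic terminus, so the primary C1 hydroxyl closes ring A by 6-endo-dig hydroalkoxylation (a bridged closure by 8-OH is prohibitively strained), and pyridine/Ac2O then acetylates the only secondary hydroxyl while the tertiary 7-OH stays free and no stereocentre is touched.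

**Compound list**
1 | (S)-2-methylbutan-1-ol | CC[C@H](C)CO | starting material
2 | 2-(triphenyl-λ5-phosphanylidene)propanal | CC(C=O)=P(c1ccccc1)(c1ccccc1)c1ccccc1 | starting material
3 | (S)-2-methylbutanal | CC[C@H](C)C=O | intermediate
4 | (2E,4S)-2,4-dimethylhex-2-enal | CC[C@H](C)/C=C(C)/C=O | intermediate
5 | diethyl [3-(trimethylsilyl)prop-2-yn-1-yl]phosphonate | CCOP(=O)(CC#C[Si](C)(C)C)OCC | starting material
6 | trimethyl[(3E,5E,7S)-5,7-dimethylnona-3,5-dien-1-yn-1-yl]silane | CC[C@H](C)/C=C(C)/C=C/C#C[Si](C)(C)C | intermediate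
7 | (3E,5E,7S)-5,7-dimethylnona-3,5-dien-1-yne | CC[C@H](C)/C=C(C)/C=C/C#C | intermediate
8 | (E)-4-methoxybut-3-en-2-one | CO/C=C/C(C)=O | starting material
9 | (E)-5-hydroxy-1-methoxypent-1-en-3-one (formed as its lithium alkoxide) | CO/C=C/C(=O)CCO | intermediate
10 | (E)-5-[(tert-butyldimethylsilyl)oxy]-1-methoxypent-1-en-3-one | CO/C=C/C(=O)CCO[Si](C)(C)C(C)(C)C | intermediate
11 | (1E,3Z)-5-[(tert-butyldimethylsilyl)oxy]-1-methoxy-3-[(triethylsilyl)oxy]penta-1,3-diene | CO/C=C/C(O[Si](CC)(CC)CC)=C/CO[Si](C)(C)C(C)(C)C | intermediate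
12 | methyl 2,2-dimethoxypropanoate | COC(=O)C(C)(OC)OC | starting material
13 | 2,2-dimethoxypropanal | CC(OC)(OC)C=O | intermediate
14 | (2R,3R,6S)-3-{[(tert-butyldimethylsilyl)oxy]methyl}-2-(1,1-dimethoxyethyl)-6-methoxy-4-[(triethylsilyl)oxy]-3,6-dihydro-2H-pyran | CO[C@@H]1C=C(O[Si](CC)(CC)CC)[C@H](CO[Si](C)(C)C(C)(C)C)[C@H](C(C)(OC)OC)O1 | intermediate
15 | (2R,3R)-3-{[(tert-butyldimethylsilyl)oxy]methyl}-2-(1,1-dimethoxyethyl)-2,3-dihydro-4H-pyran-4-one | CC(OC)(OC)[C@@H]1OC=CC(=O)[C@@H]1CO[Si](C)(C)C(C)(C)C | intermediate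
16 | (2R,3R)-3-{[(tert-butyldimethylsilyl)oxy]methyl}-2-(1,1-dimethoxyethyl)-4-[(3E,5E,7S)-5,7-dimethylnona-3,5-dien-1-yn-1-yl]-3,4-dihydro-2H-pyran-4-ol (C4 epimers) | CC(OC)(OC)[C@@H]1OC=CC(O)(C#C/C=C/C(C)=C/[C@@H](C)CC)[C@@H]1CO[Si](C)(C)C(C)(C)C | intermediate
17 | 1-[(2R,3R)-3-{[(tert-butyldimethylsilyl)oxy]methyl}-4-[(3E,5E,7S)-5,7-dimethylnona-3,5-dien-1-yn-1-yl]-6-hydroxy-3,6-dihydro-2H-pyran-2-yl]ethan-1-one (anomers) | CC(=O)[C@@H]1OC(O)C=C(C#C/C=C/C(C)=C/[C@@H](C)CC)[C@@H]1CO[Si](C)(C)C(C)(C)C | intermediate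
18 | (2E,4R,5R)-4-{[(tert-butyldimethylsilyl)oxy]methyl}-3-[(3E,5E,7S)-5,7-dimethylnona-3,5-dien-1-yn-1-yl]-5-hydroxy-6-oxohept-2-enal (formyl cis to C4) | O=C/C=C(\[C@H](CO[Si](C)(C)C(C)(C)C)[C@@H](O)C(C)=O)C#C/C=C/C(C)=C/[C@@H](C)CC | intermediate
19 | (4R,5R,6R)-4-{[(tert-butyldimethylsilyl)oxy]methyl}-3-[(3E,5E,7S)-5,7-dimethylnona-3,5-dien-1-yn-1-yl]-5,6-dihydroxy-6-methylcyclohex-2-en-1-one | CC[C@H](C)/C=C(C)/C=C/C#CC1=CC(=O)[C@](C)(O)[C@H](O)[C@H]1CO[Si](C)(C)C(C)(C)C | intermediate
20 | (4R,5R,6R)-3-[(3E,5E,7S)-5,7-dimethylnona-3,5-dien-1-yn-1-yl]-5,6-dihydroxy-4-(hydroxymethyl)-6-methylcyclohex-2-en-1-one | CC[C@H](C)/C=C(C)/C=C/C#CC1=CC(=O)[C@](C)(O)[C@H](O)[C@H]1CO | intermediate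
21 | (7R,8R,8aR)-3-[(1E,3E,5S)-3,5-dimethylhepta-1,3-dien-1-yl]-7,8-dihydroxy-7-methyl-1,7,8,8a-tetrahydro-6H-isochromen-6-one | CC[C@H](C)/C=C(C)/C=C/C1=CC2=CC(=O)[C@](C)(O)[C@H](O)[C@H]2CO1 | intermediate
22 | (7R,8R,8aR)-3-[(1E,3E,5S)-3,5-dimethylhepta-1,3-dien-1-yl]-7-hydroxy-7-methyl-6-oxo-6,7,8,8a-tetrahydro-1H-isochromen-8-yl acetate | CC[C@H](C)/C=C(C)/C=C/C1=CC2=CC(=O)[C@](C)(O)[C@H](OC(C)=O)[C@H]2CO1 | target

**Totals**
Total step count: 9. Longest linear sequence: 6 steps (steps 3, 4, 6, 7, 8, 9, from 8 to 22).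

**Three steps most likely to fail**

Step 8 (benzoin). The open enal can isomerise about C4a=C5 to the geometry that cannot cyclise. The carbene can divert into redox lactonisation through β- or ε-protonation. The catalyst enantiomer has to be matched by trial with the substrate bias at C7. The fallback sets out from 17 and comes back at 19. Compound 17 is treated with SmI2 in THF/t-BuOH at −78 °C, so that the ketyl of the unmasked aldehyde couples with the C7 ketone in a pinacol cyclisation. This gives (1RS,2S,3R,4R)-4-{[(tert-butyldimethylsilyl)oxy]methyl}-5-[(3E,5E,7S)-5,7-dimethylnona-3,5-dien-1-yn-1-yl]-2-methylcyclohex-5-ene-1,2,3-triol F1. MnO2 in CH2Cl2 then oxidises only the allylic secondary carbinol (the former aldehyde carbon) to the enone, giving 19, which is desilylated with HF·pyridine as in step 8. The facial selectivity of the pinacol step at C7 would need to be checked.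

Step 7 (acetylide addition, then transposition and ketal hydrolysis). The lactol can re-ionise under the acid needed for ketal hydrolysis and leak to a Meyer–Schuster-type dienone or to the wrong enal geometry. The fallback sets out from 15 and comes back at 17. The ketal is removed first, on the robust pyranone (pyridinium p-toluenesulfonate, wet acetone, 50 °C), to give (2R,3R)-2-acetyl-3-{[(tert-butyldimethylsilyl)oxy]methyl}-2,3-dihydro-4H-pyran-4-one F2. The methyl ketone is then masked in the flask as its lithium enolate (LiN(SiMe3)2, −78 °C) and the cerium acetylide of 7 is added to the remaining pyranone carbonyl. Quenching gives 1-[(2R,3R)-3-{[(tert-butyldimethylsilyl)oxy]methyl}-4-[(3E,5E,7S)-5,7-dimethylnona-3,5-dien-1-yn-1-yl]-4-hydroxy-3,4-dihydro-2H-pyran-2-yl]ethan-1-one F3. This needs only a brief exposure to the same acid in wet THF at 0 °C to rearrange to 17.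

Step 6 (hetero-Diels–Alder). The α-quaternary aldehyde may react slowly, and the cis selectivity and enantioselectivity are not assured for this diene. The fallback sets out from 13 and comes back at 15. The boron enolate (Bu2BOSO2CF3, Et3N, CH2Cl2, −78 °C) of (R)-4-benzyl-3-{3-[(tert-butyldimethylsilyl)oxy]propanoyl}oxazolidin-2-one F4, made from the oxazolidinone and the silyloxypropanoic acid, undergoes an Evans syn-aldol with 13. This gives (R)-4-benzyl-3-[(2R,3R)-2-{[(tert-butyldimethylsilyl)oxy]methyl}-3-hydroxy-4,4-dimethoxypentanoyl]oxazolidin-2-one F5. AlMe3 and MeONHMe·HCl convert it to (2R,3R)-2-{[(tert-butyldimethylsilyl)oxy]methyl}-3-hydroxy-N,4,4-trimethoxy-N-methylpentanamide F6. HC≡CMgBr gives (4R,5R)-4-{[(tert-butyldimethylsilyl)oxy]methyl}-5-hydroxy-6,6-dimethoxyhept-1-yn-3-one F7. AgOSO2CF3 (10 mol %) in CH2Cl2 closes the β-hydroxy ynone 6-endo to 15.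

**Further compounds**
F1 | step 8 | (1RS,2S,3R,4R)-4-{[(tert-butyldimethylsilyl)oxy]methyl}-5-[(3E,5E,7S)-5,7-dimethylnona-3,5-dien-1-yn-1-yl]-2-methylcyclohex-5-ene-1,2,3-triol | CC[C@H](C)/C=C(C)/C=C/C#CC1=CC(O)[C@](C)(O)[C@H](O)[C@H]1CO[Si](C)(C)C(C)(C)C
F2 | step 7 | (2R,3R)-2-acetyl-3-{[(tert-butyldimethylsilyl)oxy]methyl}-2,3-dihydro-4H-pyran-4-one | CC(=O)[C@@H]1OC=CC(=O)[C@@H]1CO[Si](C)(C)C(C)(C)C
F3 | step 7 | 1-[(2R,3R)-3-{[(tert-butyldimethylsilyl)oxy]methyl}-4-[(3E,5E,7S)-5,7-dimethylnona-3,5-dien-1-yn-1-yl]-4-hydroxy-3,4-dihydro-2H-pyran-2-yl]ethan-1-one (C4 epimers) | CC(=O)[C@@H]1OC=CC(O)(C#C/C=C/C(C)=C/[C@@H](C)CC)[C@@H]1CO[Si](C)(C)C(C)(C)C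
F4 | step 6 | (R)-4-benzyl-3-{3-[(tert-butyldimethylsilyl)oxy]propanoyl}oxazolidin-2-one | O=C(CCO[Si](C)(C)C(C)(C)C)N1[C@H](Cc2ccccc2)COC1=O
F5 | step 6 | (R)-4-benzyl-3-[(2R,3R)-2-{[(tert-butyldimethylsilyl)oxy]methyl}-3-hydroxy-4,4-dimethoxypentanoyl]oxazolidin-2-one | CC(OC)(OC)[C@H](O)[C@@H](CO[Si](C)(C)C(C)(C)C)C(=O)N1[C@H](Cc2ccccc2)COC1=O
F6 | step 6 | (2R,3R)-2-{[(tert-butyldimethylsilyl)oxy]methyl}-3-hydroxy-N,4,4-trimethoxy-N-methylpentanamide | CC(OC)(OC)[C@H](O)[C@@H](CO[Si](C)(C)C(C)(C)C)C(=O)N(C)OC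
F7 | step 6 | (4R,5R)-4-{[(tert-butyldimethylsilyl)oxy]methyl}-5-hydroxy-6,6-dimethoxyhept-1-yn-3-one | CC(OC)(OC)[C@H](O)[C@@H](CO[Si](C)(C)C(C)(C)C)C(=O)C#C
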